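## The problem

3,5,7-Trihydroxy-8-methoxy-4'-prenyloxyflavone (20) is a flavonol: rings A and C are fused through C4a–C8a into a benzopyranone, and ring B sits on C2. It has no stereocentre, and its only side-chain alkene carries two identical methyl groups, so nothing has to be controlled in space. Every difficulty is one of position and chemoselectivity. Ring A carries oxygen on C5, C7, C8 and C8a, with only the C8 oxygen methylated and a single C–H at C6. O1 and the C7 oxygen are mirror-related across the C8–C5 axis, so a symmetric ring A building block is desymmetrized by the first substituent it receives, and the two flanking oxygens must then be told apart. The 4'-prenyl ether is the fragile group: it ionizes in acid, can be ionized by electron-rich zerovalent palladium, rearranges on strong heating, and its alkene is attacked by peracids and dioxiranes and rules out hydrogenolysis. It cannot be introduced last either, since the 7-hydroxyl would be alkylated first, so ring B must arrive already prenylated and every later protecting group should leave without acid. The 3-hydroxyl sits on the α-carbon of a cross-conjugated enone, a position that is acidic (C3–H) but not nucleophilic. The enabling feature is that carbonyl carbon C4 lies between C4a of ring A and the C3=C2 unit bearing ring B, with O1 ortho to C4a. C4 can therefore enter as carbon monoxide between an aryl iodide and a terminal arylalkyne, and O1 can close ring C on C2.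

## Retrosynthesis

**20 ⇒ 19 (two O–Si bonds on ring A).** The last operation is chosen first because it fixes the protecting-group logic. With the prenyl ether present, benzyl ethers (hydrogenolysis) or acetal ethers (acid) on O5 and O7 would each put the side chain at risk. Two triisopropylsilyl ethers leave with buffered fluoride, so 20 is traced to bis-silyl flavonol 19. The forward step need only avoid holding the oxidation-prone flavonol as a polyanion.

**19 ⇒ 16 (C3–O bond).** C3–H of flavone 16 is the one C–H made acidic by the adjacent carbonyl. Deprotonation to 17, capture on boron as 18 and oxidative migration of C3 from boron to oxygen should give 19 in one flask. The neighbouring options are worse. Epoxidation of C2=C3 would meet the more electron-rich prenyl alkene first, and an alkyne annulation cannot carry a C3 oxygen, because C3 is the terminal alkyne carbon. The cut removes one heteroatom and frees ring C to be built by a flavone synthesis. The forward step must spare the aryl silyl ethers, the allylic ether and the trisubstituted alkene.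

**16 ⇒ 8 + 12 + 13 (C4a–C4, C4–C3 and O1–C2).** Ring C is taken apart into iodophenol 8, arylalkyne 12 and carbon monoxide (13). In the forward direction the ynone 14 and its secondary-amine adduct 15 are passed without isolation. Classical flavone routes (acyl transfer and acid cyclodehydration, or chalcone oxidation) would need an ortho-hydroxyacetophenone of ring A and acid or oxidants that the prenyl ether tolerates poorly. Here the precursors are far simpler: ring A needs only an iodine ortho to its free hydroxyl, ring B is an alkyne, and the third component is a gas. The forward reaction must make the acyl–alkyne bond faster than the direct aryl–alkyne bond, close 6-endo and not 5-exo, and leave the prenyl and silyl ethers alone.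

**12 ⇒ 11 ⇒ 9 + 10 (alkyne carbon, then O–prenyl bond).** The terminal alkyne carbon is removed by reversing a one-carbon aldehyde homologation of the Seyferth–Gilbert type, which leads to aldehyde 11. Its ether bond is cut to 4-hydroxybenzaldehyde (9) and prenyl bromide (10). This takes two steps, against three for a cross-coupling and desilylation sequence from an aryl halide, and both run in carbonate base, to which the prenyl ether is indifferent.

**8 ⇒ 7 ⇒ 6 (O–Si of the unhindered hydroxyl, then C–I).** Diol 6 is symmetric, so its two ring C–H positions are equivalent and only one mono-iodide, 7, can form. The iodine then marks its ortho hydroxyl as O1 twice over: that oxygen is the one next to the future acyl carbon, and it is flanked on both sides, so the other hydroxyl should take the bulky silyl group to give 8. Silylating before iodinating would instead leave an ortho/para choice for the halogen.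

**6 ⇒ 5 ⇒ 4 ⇒ 3 ⇒ 2 ⇒ 1 (C–O bond para to the methoxyl).** 2-Methoxyresorcinol (1) already has the three contiguous oxygens with the methyl on the middle one. The missing oxygen is para to the methoxyl, where electrophilic substitution cannot reach because both hydroxyls direct to the other positions. That carbon is, however, the only C–H without an ortho neighbour, so sterically governed C–H borylation of bis-acetal 2 should give boronate 3, and oxidation gives phenol 4. The new phenol is silylated (5) and the acetals are removed (6) before any acid-sensitive group exists.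

## Roads not taken

**Alternative 1:** The cut is C3–C4 and C2=C3, with C3 and its oxygen supplied as a one-carbon phosphorus ylide placed between two acyl carbons. In the forward step acid chloride A2 acylates ylide A3 at carbon, and the same phosphorus centre then olefinates the neighbouring aryl ester carbonyl intramolecularly, giving protected flavonol A1.
- Merits: the C3 oxygen is in place when ring C closes, so no later C–H oxidation is needed, and no transition metal or toxic gas is used.
- Weak points: A2 needs a carboxyl carbon on C4a and an aroyl ester on the hindered O1, and it must be made as an acid chloride in the presence of acetal ethers that the released HCl threatens. A3 is a basic, non-stabilized α-alkoxy ylide; half of it is consumed as base after acylation, and it can attack the aryl ester directly. Olefination of an ester carbonyl by a fully substituted acyl ylide to a tetrasubstituted enol ether is the slow member of this family and may need heating. The acetal ethers of A1 still have to be removed with acid next to the prenyl ether.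
- Comparison: this road is one operation shorter after ring closure, which is a real advantage. The chosen plan sets against it a ring A partner that needs only an iodine, three bond formations on one well-precedented catalytic cycle, and an endgame in which fluoride is the only reagent. The step saved at C3 is likely spent in making A2.

**Alternative 2:** The cut is O1–C8a. In the forward step the enol oxygen of the 2-alkoxy-1,3-diketone side chain of acylquinone A5 adds to the quinone carbon that becomes C8a, and tautomerization gives the 5,8-dihydroxyflavone A4.
- Merits: no metal is used, the C3 oxygen is present from the start, and six-membered closure through oxygen is the only geometrically sensible mode. The two new phenols are differentiated by chelation of the 5-hydroxyl to C4=O, so the 8-hydroxyl could be methylated selectively.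
- Weak points: the C8 methoxyl, which the chosen route buys with compound 1, costs an extra methylation. A5 can only be reached by raising ring A to the quinone level late, in the presence of an enolizable diketone and the prenyl alkene. Acylquinones are among the most electrophilic quinones, and the alkoxy group on the quinone is a vinylogous ester open to addition–elimination. The unchelated acetal ethers on O3 and O7 of A4 need real acid at the end.
- Comparison: in certainty of ring closure this road is probably as good as the chosen one, and it avoids both CO and strong base. It is longer (diketone assembly, oxidation, closure, methylation, deprotection), passes through a sensitive intermediate and ends in acid. The chosen plan keeps ring A at one oxidation level throughout and has the methoxyl fixed from the first compound.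

**Alternative 3:** The cut is O1–C2 and C3–C4, with a nitro group as the latent C3 oxygen. In the forward step salicylaldehyde A7 and nitrostyrene A8 combine under amine base by oxa-Michael addition and intramolecular Henry condensation to the racemic 3-nitro-2H-chromene A6.
- Merits: the annulation is metal-free, robust and cheap, and A8 would come from aldehyde 11 of the present route in one condensation.
- Weak points: A6 is at the wrong oxidation level at three ring atoms. C4 is an alkene CH that must become the carbonyl, C2 is an sp3 stereocentre that must be destroyed, and the C3–N bond must become C–O. The known ways of doing this on simple 2-aryl-3-nitrochromenes use alkaline peroxide and a later dehydrogenation, adding several operations with oxidants beside the prenyl alkene and an electron-rich ring A. A7 needs a formyl group ortho to O1 on a differentially protected ring A, which is no easier than placing iodine there, and its acetal ethers again call for acid at the end.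
- Comparison: the ring-forming step is operationally simpler and more scalable than a pressurized carbonylation, and that should be conceded. The chosen plan sets against it that ring C is formed directly at the correct oxidation level at C2 and C4, that only C3 needs one further operation, and that no stereocentre is made only to be erased.

Key step: step 9

Assumption: compounds 1, 9, 10 and 13 and every reagent on a Conditions line are purchased (LiN(iPr)2 as a solution); ring atoms of flavones are quoted in flavone numbering.

## Route

Step 1
Reactants: 1 2-methoxyresorcinol (2-methoxybenzene-1,3-diol)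
Product: 2 2-methoxy-1,3-bis(methoxymethoxy)benzene
Conditions: MOMCl, iPr2NEt, CH2Cl2, 0 °C → rt
Reagents that add atoms: chloromethyl methyl ether, COCCl
Why: O-alkylation of both phenols with the chloromethyl ether (MOM protection); acetal ethers add no arene C–H that could compete in step 2, tolerate alkaline peroxide, and can later be removed without touching an aryl silyl ether.

Step 2
Reactants: 2 2-methoxy-1,3-bis(methoxymethoxy)benzene
Product: 4 4-methoxy-3,5-bis(methoxymethoxy)phenol, via aryl pinacol boronate 3 (not isolated)
Conditions: [Ir(OMe)(cod)]2 (1.5 mol%), 4,4'-di-tert-butyl-2,2'-bipyridine (3 mol%), B2pin2, cyclohexane, 80 °C; then THF, aq. NaOH, 30% H2O2, 0 °C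
Reagents that add atoms: bis(pinacolato)diboron, CC1(C)OB(OC1(C)C)B1OC(C)(C)C(C)(C)O1 (boron unit of 3 only); hydrogen peroxide, OO
Why: Iridium-catalysed aromatic C–H borylation is governed by sterics, and the carbon para to the methoxyl is the only C–H of 2 without an ortho substituent, so 3 should form as one isomer; alkaline peroxide then moves the aryl group from boron to oxygen (boronate oxidation) to give 4.

Step 3
Reactants: 4 4-methoxy-3,5-bis(methoxymethoxy)phenol
Product: 5 [4-methoxy-3,5-bis(methoxymethoxy)phenoxy]triisopropylsilane
Conditions: iPr3SiCl, imidazole, DMF, rt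
Reagents that add atoms: chlorotriisopropylsilane, CC(C)[Si](Cl)(C(C)C)C(C)C
Why: Imidazole-promoted silylation of an unhindered phenol; the bulky TIPS group is chosen to outlast methanolic acid, amine, lithium amide and peroxide and to leave only with fluoride.

Step 4
Reactants: 5 [4-methoxy-3,5-bis(methoxymethoxy)phenoxy]triisopropylsilane
Product: 6 2-methoxy-5-(triisopropylsilyloxy)benzene-1,3-diol
Conditions: conc. HCl (cat.), MeOH, 40 °C
Reagents that add atoms: none
Why: Acid-catalysed acetal exchange cleaves both MOM ethers, with methanol carrying off the methoxymethyl unit as dimethoxymethane so that the electron-rich ring is not alkylated; aryl TIPS ethers should be stable to dilute methanolic HCl.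

Step 5
Reactants: 6 2-methoxy-5-(triisopropylsilyloxy)benzene-1,3-diol
Product: 7 4-iodo-2-methoxy-5-(triisopropylsilyloxy)benzene-1,3-diol
Conditions: N-iodosuccinimide (1.0 equiv), MeCN, −30 → 0 °C, dark
Reagents that add atoms: N-iodosuccinimide, O=C1CCC(=O)N1I
Why: Electrophilic aromatic iodination of a doubly activated ring; the two ring C–H of 6 are equivalent, each ortho to one hydroxyl and para to the other, so only one mono-iodide exists, and one equivalent of reagent at low temperature should hold the reaction there.

Step 6
Reactants: 7 4-iodo-2-methoxy-5-(triisopropylsilyloxy)benzene-1,3-diol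
Product: 8 6-iodo-2-methoxy-3,5-bis(triisopropylsilyloxy)phenol
Conditions: iPr3SiCl (1.05 equiv), imidazole, DMF, 0 °C
Reagents that add atoms: chlorotriisopropylsilane, CC(C)[Si](Cl)(C(C)C)C(C)C
Why: Sterically controlled silylation: the hydroxyl next to iodine is flanked on both sides (OMe and I) and should react far more slowly with the bulky silyl chloride than the hydroxyl flanked by OMe and H, so the phenol left free in 8 is the one ortho to iodine.

Step 7
Reactants: 9 4-hydroxybenzaldehyde; 10 prenyl bromide (1-bromo-3-methylbut-2-ene)
Product: 11 4-[(3-methylbut-2-en-1-yl)oxy]benzaldehyde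
Conditions: K2CO3, acetone, reflux
Reagents that add atoms: none
Why: Williamson ether synthesis; the phenoxide displaces the primary allylic bromide by direct SN2 substitution, and the aldehyde is untouched by carbonate.

Step 8
Reactants: 11 4-[(3-methylbut-2-en-1-yl)oxy]benzaldehyde
Product: 12 1-ethynyl-4-[(3-methylbut-2-en-1-yl)oxy]benzene
Conditions: dimethyl (1-diazo-2-oxopropyl)phosphonate, K2CO3, MeOH, 0 °C → rt
Reagents that add atoms: dimethyl (1-diazo-2-oxopropyl)phosphonate, CC(=O)C(=[N+]=[N-])P(=O)(OC)OC
Why: Seyferth–Gilbert homologation with the Ohira–Bestmann reagent converts the non-enolizable aryl aldehyde into the terminal alkyne under K2CO3/MeOH, conditions to which an aryl allyl ether is inert.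

Step 9
Reactants: 8 6-iodo-2-methoxy-3,5-bis(triisopropylsilyloxy)phenol; 12 1-ethynyl-4-[(3-methylbut-2-en-1-yl)oxy]benzene; 13 carbon monoxide
Product: 16 8-methoxy-2-{4-[(3-methylbut-2-en-1-yl)oxy]phenyl}-5,7-bis(triisopropylsilyloxy)-4H-chromen-4-one, via ynone 14 (not isolated), via enaminone 15 (not isolated)
Conditions: PdCl2(PPh3)2 (5 mol%), CO (5 bar), Et2NH, 60 °C
Reagents that add atoms: diethylamine, CCNCC (present in 15 only, released again on ring closure)
Why: Carbonylative Sonogashira coupling followed by amine-mediated cyclization, the known palladium-catalysed route from 2-iodophenols, CO and terminal arylalkynes to flavones in a secondary amine. PdCl2(PPh3)2 is reduced in the flask to zerovalent palladium, which inserts into the C–I bond of 8; migratory insertion of CO gives the aroylpalladium iodide, and amine-assisted transfer of the acetylide of 12 with reductive elimination forms C4a–C4 and C4–C3 in ynone 14. Diethylamine adds to 14 to give enaminone 15, whose phenolic oxygen attacks the amine-bearing carbon and expels the amine, forming O1–C2. Ring C thus closes in the 6-endo mode by addition–elimination; the 5-exo closure to an aurone is shut off because in 15 the electrophilic carbon is C2 alone. No stereocentre is formed. Acyl coupling must outrun CO-free alkynylation (which would end in a 2-arylbenzofuran) and amide formation: copper is omitted, CO is kept under pressure, the electron-rich, doubly ortho-substituted aryl group should migrate readily to CO, and the acidic arylalkyne should be transferred faster than the amine attacks the acyl complex. The regiochemistry is fixed by 8, whose only free hydroxyl is ortho to iodine and next to the methoxyl carbon, so it can only become O1 beside C8. The trisubstituted prenyl alkene binds poorly to CO-saturated, phosphine-ligated zerovalent palladium at 60 °C, so ionization of the aryl prenyl ether is not expected, and TIPS ethers tolerate the amine.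

Step 10
Reactants: 16 8-methoxy-2-{4-[(3-methylbut-2-en-1-yl)oxy]phenyl}-5,7-bis(triisopropylsilyloxy)-4H-chromen-4-one
Product: 19 3-hydroxy-8-methoxy-2-{4-[(3-methylbut-2-en-1-yl)oxy]phenyl}-5,7-bis(triisopropylsilyloxy)-4H-chromen-4-one, via 3-lithioflavone 17 (not isolated), via lithium borate 18 (not isolated)
Conditions: LiN(iPr)2, THF, −78 °C; B(OMe)3, −78 → 0 °C; then AcOH, 30% H2O2, 0 °C
Reagents that add atoms: lithium diisopropylamide, [Li]N(C(C)C)C(C)C (lithium of 17 and 18 only); trimethyl borate, COB(OC)OC (boron unit of 18 only); hydrogen peroxide, OO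
Why: Deprotonation of the vinylic C3–H (α to the carbonyl, lithium held by the carbonyl oxygen) is the known mode of metalation of flavones; 17 is trapped by the borate ester as 18, and peroxide in acetic acid induces the 1,2-shift of C3 from boron to oxygen (boronate oxidation), conditions that should spare aryl TIPS ethers and the prenyl alkene at 0 °C.

Step 11
Reactants: 19 3-hydroxy-8-methoxy-2-{4-[(3-methylbut-2-en-1-yl)oxy]phenyl}-5,7-bis(triisopropylsilyloxy)-4H-chromen-4-one
Product: 20 3,5,7-trihydroxy-8-methoxy-2-{4-[(3-methylbut-2-en-1-yl)oxy]phenyl}-4H-chromen-4-one (3,5,7-trihydroxy-8-methoxy-4'-prenyloxyflavone)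
Conditions: Bu4NF, AcOH, THF, 0 °C, under argon
Reagents that add atoms: none
Why: Fluoride cleaves both aryl Si–O bonds (desilylation; phenoxides are good leaving groups at silicon); acetic acid buffers the medium so that the flavonol is not exposed as an air-sensitive polyanion, and nothing in the step can ionize or isomerize the prenyl ether.

## Compound list

1 | 2-methoxyresorcinol (2-methoxybenzene-1,3-diol) | COc1c(O)cccc1O | starting material
2 | 2-methoxy-1,3-bis(methoxymethoxy)benzene | COCOc1cccc(OCOC)c1OC | intermediate
3 | 2-[4-methoxy-3,5-bis(methoxymethoxy)phenyl]-4,4,5,5-tetramethyl-1,3,2-dioxaborolane | COCOc1cc(B2OC(C)(C)C(C)(C)O2)cc(OCOC)c1OC | intermediate (not isolated)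
4 | 4-methoxy-3,5-bis(methoxymethoxy)phenol | COCOc1cc(O)cc(OCOC)c1OC | intermediate
5 | [4-methoxy-3,5-bis(methoxymethoxy)phenoxy]triisopropylsilane | COCOc1cc(O[Si](C(C)C)(C(C)C)C(C)C)cc(OCOC)c1OC | intermediate
6 | 2-methoxy-5-(triisopropylsilyloxy)benzene-1,3-diol | COc1c(O)cc(O[Si](C(C)C)(C(C)C)C(C)C)cc1O | intermediate
7 | 4-iodo-2-methoxy-5-(triisopropylsilyloxy)benzene-1,3-diol | COc1c(O)cc(O[Si](C(C)C)(C(C)C)C(C)C)c(I)c1O | intermediate
8 | 6-iodo-2-methoxy-3,5-bis(triisopropylsilyloxy)phenol | COc1c(O[Si](C(C)C)(C(C)C)C(C)C)cc(O[Si](C(C)C)(C(C)C)C(C)C)c(I)c1O | intermediate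
9 | 4-hydroxybenzaldehyde | O=Cc1ccc(O)cc1 | starting material
10 | prenyl bromide (1-bromo-3-methylbut-2-ene) | CC(C)=CCBr | starting material
11 | 4-[(3-methylbut-2-en-1-yl)oxy]benzaldehyde | CC(C)=CCOc1ccc(C=O)cc1 | intermediate
12 | 1-ethynyl-4-[(3-methylbut-2-en-1-yl)oxy]benzene | C#Cc1ccc(OCC=C(C)C)cc1 | intermediate
13 | carbon monoxide | [C-]#[O+] | starting material
14 | 1-[2-hydroxy-3-methoxy-4,6-bis(triisopropylsilyloxy)phenyl]-3-{4-[(3-methylbut-2-en-1-yl)oxy]phenyl}prop-2-yn-1-one | COc1c(O[Si](C(C)C)(C(C)C)C(C)C)cc(O[Si](C(C)C)(C(C)C)C(C)C)c(C(=O)C#Cc2ccc(OCC=C(C)C)cc2)c1O | intermediate (not isolated)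
15 | (E)-3-(diethylamino)-1-[2-hydroxy-3-methoxy-4,6-bis(triisopropylsilyloxy)phenyl]-3-{4-[(3-methylbut-2-en-1-yl)oxy]phenyl}prop-2-en-1-one (E drawn; either geometry would close) | COc1c(O[Si](C(C)C)(C(C)C)C(C)C)cc(O[Si](C(C)C)(C(C)C)C(C)C)c(C(=O)/C=C(/N(CC)CC)c2ccc(OCC=C(C)C)cc2)c1O | intermediate (not isolated)
16 | 8-methoxy-2-{4-[(3-methylbut-2-en-1-yl)oxy]phenyl}-5,7-bis(triisopropylsilyloxy)-4H-chromen-4-one | COc1c(O[Si](C(C)C)(C(C)C)C(C)C)cc(O[Si](C(C)C)(C(C)C)C(C)C)c2c(=O)cc(-c3ccc(OCC=C(C)C)cc3)oc12 | intermediate
17 | 3-lithio-8-methoxy-2-{4-[(3-methylbut-2-en-1-yl)oxy]phenyl}-5,7-bis(triisopropylsilyloxy)-4H-chromen-4-one | COc1c(O[Si](C(C)C)(C(C)C)C(C)C)cc(O[Si](C(C)C)(C(C)C)C(C)C)c2c(=O)c([Li])c(-c3ccc(OCC=C(C)C)cc3)oc12 | intermediate (not isolated)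
18 | lithium trimethoxy[8-methoxy-2-{4-[(3-methylbut-2-en-1-yl)oxy]phenyl}-4-oxo-5,7-bis(triisopropylsilyloxy)-4H-chromen-3-yl]borate | [Li+].COc1c(O[Si](C(C)C)(C(C)C)C(C)C)cc(O[Si](C(C)C)(C(C)C)C(C)C)c2c(=O)c([B-](OC)(OC)OC)c(-c3ccc(OCC=C(C)C)cc3)oc12 | intermediate (not isolated)
19 | 3-hydroxy-8-methoxy-2-{4-[(3-methylbut-2-en-1-yl)oxy]phenyl}-5,7-bis(triisopropylsilyloxy)-4H-chromen-4-one | COc1c(O[Si](C(C)C)(C(C)C)C(C)C)cc(O[Si](C(C)C)(C(C)C)C(C)C)c2c(=O)c(O)c(-c3ccc(OCC=C(C)C)cc3)oc12 | intermediate
20 | 3,5,7-trihydroxy-8-methoxy-2-{4-[(3-methylbut-2-en-1-yl)oxy]phenyl}-4H-chromen-4-one (3,5,7-trihydroxy-8-methoxy-4'-prenyloxyflavone) | COc1c(O)cc(O)c2c(=O)c(O)c(-c3ccc(OCC=C(C)C)cc3)oc12 | target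

## Step count and least certain steps

Total: 11 steps. Longest linear sequence: 9 steps (steps 1–6, then 9–11); the alkyne branch is steps 7 and 8.

**Step 9 (key step).** The most likely failure is slow oxidative addition into the electron-rich, doubly ortho-flanked C–I bond. That would let catalyst decay, hydrodeiodination, capture of the acylpalladium by the amine (amide formation), or CO-free alkynylation with benzofuran closure take over.
Fallback, from 8 and 12 back to 16: the three bonds are made in separate polar steps, with C4 supplied by a carbamoyl chloride in place of CO.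
- Alkyne 12 is deprotonated with n-BuLi (THF, −78 °C) to lithium {4-[(3-methylbut-2-en-1-yl)oxy]phenyl}ethynide F1.
- F1 with N-methoxy-N-methylcarbamoyl chloride should give the alkynyl Weinreb amide N-methoxy-N-methyl-3-{4-[(3-methylbut-2-en-1-yl)oxy]phenyl}prop-2-ynamide F2.
- Iodophenol 8 is converted by MeMgCl into chloromagnesium 2-iodo-6-methoxy-3,5-bis(triisopropylsilyloxy)phenolate F3.
- Iodine–magnesium exchange on F3 with i-PrMgCl·LiCl gives the aryl Grignard reagent chloromagnesium 2-(chloromagnesio)-6-methoxy-3,5-bis(triisopropylsilyloxy)phenolate F4.
- Addition of F4 to F2 and aqueous work-up should give ynone 14, here isolated (Weinreb ketone synthesis).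
- 14 in Et2NH/EtOH at room temperature should close to flavone 16 through 15.

**Step 10.** The steps most likely to fail are the fate of the α-boryl enone and of the side chain in the oxidizing medium: protodeboronation before oxygen transfer, or slow epoxidation of the prenyl alkene by peracetic acid formed from H2O2 and AcOH. Partial consumption of the amide base elsewhere is a lesser concern.
Fallback, from 16 to 20: 16 is lithiated as before to 17, which is oxygenated directly with bis(trimethylsilyl) peroxide (electrophilic oxygenation of an organolithium). This should give 8-methoxy-2-{4-[(3-methylbut-2-en-1-yl)oxy]phenyl}-5,7-bis(triisopropylsilyloxy)-3-(trimethylsilyloxy)-4H-chromen-4-one F5. No boron and no aqueous peracid are involved. F5 is carried into the conditions of step 11, where fluoride removes all three silyl groups to give 20.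

**Step 6.** Site selectivity of the silylation may erode: the hydroxyl ortho to iodine is the more acidic one and could compete, or bis-silylation could occur.
Fallback, from 7 to 16: the order of events is reversed, so that ring closure itself distinguishes the two hydroxyls.
- Iodo-diol 7 is taken into the carbonylative annulation with 12 and 13 under the conditions of step 9; only the hydroxyl ortho to the new acyl group can close ring C.
- The ynone 1-[2,4-dihydroxy-3-methoxy-6-(triisopropylsilyloxy)phenyl]-3-{4-[(3-methylbut-2-en-1-yl)oxy]phenyl}prop-2-yn-1-one F6 and its amine adduct (E)-3-(diethylamino)-1-[2,4-dihydroxy-3-methoxy-6-(triisopropylsilyloxy)phenyl]-3-{4-[(3-methylbut-2-en-1-yl)oxy]phenyl}prop-2-en-1-one F7 are passed without isolation.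
- They should lead to 7-hydroxy-8-methoxy-2-{4-[(3-methylbut-2-en-1-yl)oxy]phenyl}-5-(triisopropylsilyloxy)-4H-chromen-4-one F8.
- The single free hydroxyl of F8 is then silylated (iPr3SiCl, imidazole, DMF) to give 16.

**Step 5.** Over-iodination at the second, equally activated ring position and oxidative degradation of the very electron-rich diol are the likely problems.
Fallback, from 5 to 7: iodine is introduced by directed ortho-metalation before the diol is unveiled.
- Bis-acetal 5 is lithiated with n-BuLi (THF, −78 °C) ortho to a MOM ether (its two ring C–H are equivalent) to give [2-lithio-4-methoxy-3,5-bis(methoxymethoxy)phenoxy]triisopropylsilane F9.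
- F9 is quenched cold with I2 to give [2-iodo-4-methoxy-3,5-bis(methoxymethoxy)phenoxy]triisopropylsilane F10; one equivalent of base can place only one iodine.
- Methanolic HCl as in step 4 then gives 7.

## Further compounds

F1 | step 9 | lithium {4-[(3-methylbut-2-en-1-yl)oxy]phenyl}ethynide | [Li]C#Cc1ccc(OCC=C(C)C)cc1
F2 | step 9 | N-methoxy-N-methyl-3-{4-[(3-methylbut-2-en-1-yl)oxy]phenyl}prop-2-ynamide | CON(C)C(=O)C#Cc1ccc(OCC=C(C)C)cc1
F3 | step 9 | chloromagnesium 2-iodo-6-methoxy-3,5-bis(triisopropylsilyloxy)phenolate | COc1c(O[Si](C(C)C)(C(C)C)C(C)C)cc(O[Si](C(C)C)(C(C)C)C(C)C)c(I)c1O[Mg]Cl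
F4 | step 9 | chloromagnesium 2-(chloromagnesio)-6-methoxy-3,5-bis(triisopropylsilyloxy)phenolate | COc1c(O[Si](C(C)C)(C(C)C)C(C)C)cc(O[Si](C(C)C)(C(C)C)C(C)C)c([Mg]Cl)c1O[Mg]Cl
F5 | step 10 | 8-methoxy-2-{4-[(3-methylbut-2-en-1-yl)oxy]phenyl}-5,7-bis(triisopropylsilyloxy)-3-(trimethylsilyloxy)-4H-chromen-4-one | COc1c(O[Si](C(C)C)(C(C)C)C(C)C)cc(O[Si](C(C)C)(C(C)C)C(C)C)c2c(=O)c(O[Si](C)(C)C)c(-c3ccc(OCC=C(C)C)cc3)oc12
F6 | step 6 | 1-[2,4-dihydroxy-3-methoxy-6-(triisopropylsilyloxy)phenyl]-3-{4-[(3-methylbut-2-en-1-yl)oxy]phenyl}prop-2-yn-1-one | COc1c(O)cc(O[Si](C(C)C)(C(C)C)C(C)C)c(C(=O)C#Cc2ccc(OCC=C(C)C)cc2)c1O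
F7 | step 6 | (E)-3-(diethylamino)-1-[2,4-dihydroxy-3-methoxy-6-(triisopropylsilyloxy)phenyl]-3-{4-[(3-methylbut-2-en-1-yl)oxy]phenyl}prop-2-en-1-one | COc1c(O)cc(O[Si](C(C)C)(C(C)C)C(C)C)c(C(=O)/C=C(/N(CC)CC)c2ccc(OCC=C(C)C)cc2)c1O
F8 | step 6 | 7-hydroxy-8-methoxy-2-{4-[(3-methylbut-2-en-1-yl)oxy]phenyl}-5-(triisopropylsilyloxy)-4H-chromen-4-one | COc1c(O)cc(O[Si](C(C)C)(C(C)C)C(C)C)c2c(=O)cc(-c3ccc(OCC=C(C)C)cc3)oc12
F9 | step 5 | [2-lithio-4-methoxy-3,5-bis(methoxymethoxy)phenoxy]triisopropylsilane | COCOc1c([Li])c(O[Si](C(C)C)(C(C)C)C(C)C)cc(OCOC)c1OC
F10 | step 5 | [2-iodo-4-methoxy-3,5-bis(methoxymethoxy)phenoxy]triisopropylsilane | COCOc1c(I)c(O[Si](C(C)C)(C(C)C)C(C)C)cc(OCOC)c1OC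
A1 | alternative 1 | 8-methoxy-5,7-bis(methoxymethoxy)-2-{4-[(3-methylbut-2-en-1-yl)oxy]phenyl}-3-[2-(trimethylsilyl)ethoxy]-4H-chromen-4-one | COCOc1cc(OCOC)c2c(=O)c(OCC[Si](C)(C)C)c(-c3ccc(OCC=C(C)C)cc3)oc2c1OC
A2 | alternative 1 | 3-methoxy-4,6-bis(methoxymethoxy)-2-({4-[(3-methylbut-2-en-1-yl)oxy]benzoyl}oxy)benzoyl chloride | COCOc1cc(OCOC)c(C(=O)Cl)c(OC(=O)c2ccc(OCC=C(C)C)cc2)c1OC
A3 | alternative 1 | triphenyl{[2-(trimethylsilyl)ethoxy]methylidene}phosphorane | C[Si](C)(C)CCOC=P(c1ccccc1)(c1ccccc1)c1ccccc1
A4 | alternative 2 | 5,8-dihydroxy-3,7-bis(methoxymethoxy)-2-{4-[(3-methylbut-2-en-1-yl)oxy]phenyl}-4H-chromen-4-one | COCOc1cc(O)c2c(=O)c(OCOC)c(-c3ccc(OCC=C(C)C)cc3)oc2c1O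
A5 | alternative 2 | 2-(methoxymethoxy)-5-(2-(methoxymethoxy)-3-{4-[(3-methylbut-2-en-1-yl)oxy]phenyl}-3-oxopropanoyl)cyclohexa-2,5-diene-1,4-dione (racemic, enolizable) | COCOC1=CC(=O)C(C(=O)C(OCOC)C(=O)c2ccc(OCC=C(C)C)cc2)=CC1=O
A6 | alternative 3 | 8-methoxy-5,7-bis(methoxymethoxy)-2-{4-[(3-methylbut-2-en-1-yl)oxy]phenyl}-3-nitro-2H-chromene (racemic) | COCOc1cc(OCOC)c2c(c1OC)OC(c1ccc(OCC=C(C)C)cc1)C([N+](=O)[O-])=C2
A7 | alternative 3 | 2-hydroxy-3-methoxy-4,6-bis(methoxymethoxy)benzaldehyde | COCOc1cc(OCOC)c(C=O)c(O)c1OC
A8 | alternative 3 | (E)-1-[(3-methylbut-2-en-1-yl)oxy]-4-(2-nitroethenyl)benzene | CC(C)=CCOc1ccc(/C=C/[N+](=O)[O-])cc1
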